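**Plan**

- Retrosynthetic cuts, in order: the C-17 methylene; C-8–C-9 (the 14-membered ring); the C-3/C-4 epoxide oxygen; C-5–C-6; C-4–C-5 and C-3=C-4; C-9=C-10; then both lactone bonds O–C-12 and C-15–C-1 together; C-1=C-2; back to nerol, which supplies C-10 to C-14 and C-1.
- Forward order: nerol epoxide → enal; the seven-membered lactone ring (O, C-12, C-13, C-14, C-1, C-15, C-16) is made first; the chain is then grown from C-3 out to C-8 and from C-10 to C-9; the 14-membered carbocycle is closed last at C-8–C-9; the methylene goes on at the end.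
- Enabling feature: C-1 and C-12 are 1,4-related across C-14/C-13; C-12 is a tertiary C–O next to the C-11 carbinol, the footprint of a C-11/C-12 epoxide opened at its tertiary end; C-1 is β to C-3. A malonate, nucleophilic first at carbon and then at oxygen, can therefore add to a C-1=C-2–C-3 enal and open the epoxide in one flask.
- Stereochemistry: C-11 and C-12 from Sharpless epoxidation of the Z-allylic alcohol (C-12 inverted during lactonization); C-1 from the aminocatalyst; C-6 and the Z C-3=C-4 alkene from a catalyst-set C-3 allylboronate through a chair allylboration; the C-3/C-4 epoxide from C-6–OH-directed vanadium epoxidation; Z C-7=C-8 from a Z-vinyl iodide coupled with retention.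

Key step: step 4

Assumption: positions are given in cembrane numbering (C-1 carries the lactone α-carbon C-15, C-16 is the lactone carbonyl, C-17 the exocyclic methylene, C-12 carries the lactone oxygen); (tributylstannyl)methanol and both enantiomers of diphenylprolinol trimethylsilyl ether are taken as purchasable.

**Route**

Step 1
Reactants: 1 nerol, (2Z)-3,7-dimethylocta-2,6-dien-1-ol
Product: 2 (2R,3S)-2,3-epoxynerol, [(2R,3S)-3-methyl-3-(4-methylpent-3-en-1-yl)oxiran-2-yl]methanol
Conditions: Ti(OiPr)4 (cat.), D-(−)-diethyl tartrate (cat.), t-BuOOH, 4 Å MS, CH2Cl2, −20 °C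
Reagents that add atoms: tert-butyl hydroperoxide, CC(C)(C)OO
Why: Sharpless asymmetric epoxidation acts only on the allylic Z-alkene, and the D-(−)-tartrate complex should deliver oxygen to the face that gives the (2R,3S) cis-epoxide, which fixes C-11 as R and C-12 as S (to be inverted in step 4).

Step 2
Reactants: 2 (2R,3S)-2,3-epoxynerol
Product: 3 tert-butyl{[(2R,3S)-3-methyl-3-(4-methylpent-3-en-1-yl)oxiran-2-yl]methoxy}diphenylsilane
Conditions: t-BuPh2SiCl, imidazole, CH2Cl2, 0 °C to rt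
Reagents that add atoms: tert-butyl(chloro)diphenylsilane, CC(C)(C)[Si](Cl)(c1ccccc1)c1ccccc1
Why: Silylation of the primary alcohol gives an acid-stable ether that survives step 4 and whose inductive pull disfavours later ionization at C-11.

Step 3
Reactants: 3 silyl ether of epoxynerol
Product: 4 (2E)-5-[(2S,3R)-3-{[tert-butyl(diphenyl)silyl]oxymethyl}-2-methyloxiran-2-yl]pent-2-enal
Conditions: crotonaldehyde (excess), second-generation Hoveyda–Grubbs catalyst (cat.), CH2Cl2, 40 °C
Reagents that add atoms: (E)-crotonaldehyde, C/C=C/C=O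
Why: Olefin cross-metathesis exchanges the isopropylidene terminus for the conjugated aldehyde with loss of a volatile alkene, and the E-enal is the thermodynamic product.

Step 4
Reactants: 4 epoxy enal; 5 di-tert-butyl malonate
Product: 8 2-[(4S,7R)-7-[(1R)-2-{[tert-butyl(diphenyl)silyl]oxy}-1-hydroxyethyl]-7-methyl-2-oxooxepan-4-yl]acetaldehyde, via Michael adduct 6 (not isolated), via carboxy lactone 7 (not isolated)
Conditions: (R)-2-[diphenyl(trimethylsilyloxy)methyl]pyrrolidine (10 mol%), EtOH, 0 °C to rt; evaporate, then CF3CO2H, CH2Cl2, 0 °C to rt; evaporate, then pyridine, toluene, 90 °C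
Reagents that add atoms: none
Why: The secondary-amine catalyst converts enal 4 into an s-trans E-iminium ion, one face of which is shielded by the diphenyl(silyloxy)methyl group, so malonate 5 adds in Michael fashion to C-1 from the open face and sets C-1 as S (catalyst control; closest known type is the aminocatalytic malonate addition to enals), the epoxide being inert at this neutral stage. On acidification the epoxide is protonated and the carbonyl oxygen of one tert-butyl ester attacks C-12 with inversion while isobutene is lost, a 7-exo-tet closure of the lactone ring (O, C-12, C-13, C-14, C-1, C-15, C-16) of the known acid-promoted epoxy ester to hydroxy lactone type. C-12 therefore becomes R by stereospecific inversion of the (12S) epoxide carbon from step 1, and C-11 keeps its R configuration and emerges as the free carbinol. The step needs attack at C-12 and not at C-11: C-12 is tertiary and carries the developing positive charge, the exo seven-membered mode beats the endo eight-membered one, and the silyloxymethyl group on C-10 destabilizes charge at C-11. The second ester is cleaved to acid 7, which loses CO2 on warming, so both lactone bonds (O–C-12 and C-15–C-1) arise in one flask from a linear precursor.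

Step 5
Reactants: 8 hydroxy lactone aldehyde
Product: 9 2-[(4S,7R)-7-[(1R)-1-{[tert-butyl(dimethyl)silyl]oxy}-2-{[tert-butyl(diphenyl)silyl]oxy}ethyl]-7-methyl-2-oxooxepan-4-yl]acetaldehyde
Conditions: t-BuMe2SiOTf, 2,6-lutidine, CH2Cl2, −78 °C
Reagents that add atoms: tert-butyldimethylsilyl trifluoromethanesulfonate, CC(C)(C)[Si](C)(C)OS(=O)(=O)C(F)(F)F
Why: The silyl triflate silylates the hindered C-11 carbinol at low temperature, where the lutidine base is too weak to enolize the aldehyde.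

Step 6
Reactants: 9 silyl-protected lactone aldehyde
Product: 10 (4S,7R)-7-[(1R)-1-{[tert-butyl(dimethyl)silyl]oxy}-2-{[tert-butyl(diphenyl)silyl]oxy}ethyl]-4-[(2Z)-3-iodobut-2-en-1-yl]-7-methyloxepan-2-one
Conditions: EtPPh3I, n-BuLi, THF, then I2, −78 °C; NaN(SiMe3)2; then 9, −78 °C to rt
Reagents that add atoms: ethyltriphenylphosphonium iodide, CC[P+](c1ccccc1)(c1ccccc1)c1ccccc1.[I-]; iodine, II
Why: Stork–Zhao-type Wittig olefination with the α-iodo ylide proceeds through the kinetic cis-oxaphosphetane and should give the Z-iodoalkene (iodine cis to C-2), the lactone being inert to the ylide at low temperature.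

Step 7
Reactants: 10 Z-vinyl iodide
Product: 11 (4S,7R)-7-[(1R)-1-{[tert-butyl(dimethyl)silyl]oxy}-2-hydroxyethyl]-4-[(2Z)-3-iodobut-2-en-1-yl]-7-methyloxepan-2-one
Conditions: Bu4NF, AcOH, THF/H2O, rt
Reagents that add atoms: none
Why: Acetic-acid-buffered fluoride desilylation removes the unhindered primary diphenylsilyl ether while the secondary silyl ether next to the quaternary C-12 stays, and the buffer suppresses silyl migration and lactone opening.

Step 8
Reactants: 11 primary alcohol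
Product: 12 (2S)-2-{[tert-butyl(dimethyl)silyl]oxy}-2-[(2R,5S)-5-[(2Z)-3-iodobut-2-en-1-yl]-2-methyl-7-oxooxepan-2-yl]acetaldehyde
Conditions: Dess–Martin periodinane, CH2Cl2, 0 °C to rt
Reagents that add atoms: none
Why: Dess–Martin oxidation gives the α-silyloxy aldehyde under near-neutral conditions that leave C-11 configurationally intact.

Step 9
Reactants: 12 α-silyloxy aldehyde
Product: 13 (4S,7R)-7-[(1R)-1-{[tert-butyl(dimethyl)silyl]oxy}prop-2-en-1-yl]-4-[(2Z)-3-iodobut-2-en-1-yl]-7-methyloxepan-2-one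
Conditions: Ph3PCH3Br, KN(SiMe3)2, THF, −78 to 0 °C
Reagents that add atoms: methyltriphenylphosphonium bromide, C[P+](c1ccccc1)(c1ccccc1)c1ccccc1.[Br-]
Why: Wittig methylenation brings in C-9 as a terminal vinyl group, the aldehyde reacting far faster than the lactone carbonyl.

Step 10
Reactants: 13 vinyl iodide
Product: 14 (4S,7R)-7-[(1R)-1-{[tert-butyl(dimethyl)silyl]oxy}prop-2-en-1-yl]-4-[(2Z)-4-hydroxy-3-methylbut-2-en-1-yl]-7-methyloxepan-2-one
Conditions: Bu3SnCH2OH, Pd(PPh3)4 (cat.), toluene, 90 °C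
Reagents that add atoms: (tributylstannyl)methanol, CCCC[Sn](CCCC)(CCCC)CO
Why: Stille coupling replaces iodine by the hydroxymethyl carbon C-5 with retention of alkene geometry, giving the Z-allylic alcohol.

Step 11
Reactants: 14 Z-allylic alcohol
Product: 15 (2Z)-4-[(4S,7R)-7-[(1R)-1-{[tert-butyl(dimethyl)silyl]oxy}prop-2-en-1-yl]-7-methyl-2-oxooxepan-4-yl]-2-methylbut-2-en-1-yl methyl carbonate
Conditions: ClCO2Me, pyridine, CH2Cl2, 0 °C
Reagents that add atoms: methyl chloroformate, COC(=O)Cl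
Why: Acylation turns the primary allylic alcohol into the carbonate leaving group needed for copper-catalysed substitution.

Step 12
Reactants: 15 Z-allylic carbonate
Product: 16 (4S,7R)-7-[(1R)-1-{[tert-butyl(dimethyl)silyl]oxy}prop-2-en-1-yl]-7-methyl-4-[(2R)-3-methyl-2-(4,4,5,5-tetramethyl-1,3,2-dioxaborolan-2-yl)but-3-en-1-yl]oxepan-2-one
Conditions: CuCl (cat.), C2-symmetric 2,3-bis(tert-butylmethylphosphino)quinoxaline (cat.) of the appropriate handedness, KOtBu (cat.), B2pin2, THF, 0 °C to rt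
Reagents that add atoms: bis(pinacolato)diboron, CC1(C)OB(OC1(C)C)B1OC(C)(C)C(C)(C)O1
Why: Copper-catalysed γ-selective (SN2′) allylic borylation places boron on C-3 and moves the alkene to C-4=C-5, the chiral bisphosphine–copper boryl choosing the alkene face so that C-3 should be R (the ligand enantiomer is chosen as the one that delivers this configuration and would be confirmed on a model).

Step 13
Reactants: 17 but-2-yn-1-ol
Product: 19 (2Z)-3-iodobut-2-en-1-ol, via alkenylalanate 18 (not isolated)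
Conditions: NaAlH2(OCH2CH2OMe)2, THF, 0 °C; then I2, −78 °C
Reagents that add atoms: iodine, II
Why: Hydroxyl-directed trans-hydroalumination puts aluminium on the distal alkyne carbon in a five-membered alanate, and iodinolysis with retention gives the Z-iodoalkene (iodine cis to the carbinol carbon).

Step 14
Reactants: 19 (2Z)-3-iodobut-2-en-1-ol
Product: 20 (2Z)-3-iodobut-2-enal
Conditions: MnO2, CH2Cl2, rt
Reagents that add atoms: none
Why: Manganese dioxide oxidizes the allylic alcohol selectively to the enal under neutral conditions that should preserve the Z geometry.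

Step 15
Reactants: 16 (3R)-allylboronate; 20 (2Z)-3-iodobut-2-enal
Product: 21 (4S,7R)-7-[(1R)-1-{[tert-butyl(dimethyl)silyl]oxy}prop-2-en-1-yl]-4-[(2Z,5R,6Z)-5-hydroxy-7-iodo-3-methylocta-2,6-dien-1-yl]-7-methyloxepan-2-one
Conditions: toluene, 40 °C; then aq. NaHCO3
Reagents that add atoms: none
Why: Allylboration through a closed Zimmerman–Traxler chair forms C-5–C-6; the C-2 chain on the boron-bearing carbon sits axial to avoid A(1,2) strain with the 2-methyl group, which should give the Z C-3=C-4 alkene and transfer the C-3 configuration to C-6 as R.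

Step 16
Reactants: 21 homoallylic alcohol
Product: 22 (4S,7R)-7-[(1R)-1-{[tert-butyl(dimethyl)silyl]oxy}prop-2-en-1-yl]-4-{[(2R,3S)-3-[(2R,3Z)-2-hydroxy-4-iodopent-3-en-1-yl]-3-methyloxiran-2-yl]methyl}-7-methyloxepan-2-one
Conditions: VO(acac)2 (cat.), t-BuOOH, CH2Cl2, 0 °C to rt
Reagents that add atoms: tert-butyl hydroperoxide, CC(C)(C)OO
Why: Hydroxyl-directed vanadium epoxidation of the Z-homoallylic alcohol goes through a chair vanadate in which A(1,3) strain fixes the C-5 rotamer and the C-7 substituent avoids the C-4 methyl, so oxygen should arrive syn to the C-6 hydroxyl and give the (3R,4S) epoxide, the electron-poor iodoalkene and the undirected vinyl group being left alone.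

Step 17
Reactants: 22 epoxy alcohol
Product: 23 (4S,7R)-7-[(1R)-1-{[tert-butyl(dimethyl)silyl]oxy}prop-2-en-1-yl]-4-{[(2R,3S)-3-[(2R,3Z)-2-{[tert-butyl(dimethyl)silyl]oxy}-4-iodopent-3-en-1-yl]-3-methyloxiran-2-yl]methyl}-7-methyloxepan-2-one
Conditions: t-BuMe2SiCl, imidazole, DMAP (cat.), DMF, rt
Reagents that add atoms: tert-butyl(chloro)dimethylsilane, CC(C)(C)[Si](C)(C)Cl
Why: Silylation under non-acidic conditions masks the C-6 hydroxyl for the borane and enolate steps without touching the epoxide.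

Step 18
Reactants: 23 bis-silyl ether
Product: 25 (1S,3R,4S,6R,7Z,11R,12R)-6,11-bis{[tert-butyl(dimethyl)silyl]oxy}-3,4-epoxy-17-norcembr-7-en-16,12-olide, via alkylborane 24 (not isolated)
Conditions: 9-BBN, THF, rt; then slow addition to Pd(dppf)Cl2 (cat.), AsPh3, Cs2CO3, DMF/THF/H2O, 50 °C, high dilution
Reagents that add atoms: none
Why: Hydroboration is selective for the terminal vinyl group, and the intramolecular B-alkyl Suzuki–Miyaura coupling closes the 14-membered carbocycle at C-8–C-9 with retention of the Z geometry at C-7=C-8.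

Step 19
Reactants: 25 macrocyclic lactone
Product: 28 (1S,3R,4S,6R,7Z,11R,12R)-6,11-bis{[tert-butyl(dimethyl)silyl]oxy}-3,4-epoxycembra-7,15(17)-dien-16,12-olide, via Mannich base 26 (not isolated), via ammonium iodide 27 (not isolated)
Conditions: LiN(iPr)2, THF, −78 °C; CH2=NMe2 I, −78 to 0 °C; then MeI, CH2Cl2/MeOH, rt; then DBU, CH2Cl2
Reagents that add atoms: N,N-dimethylmethyleneiminium iodide (Eschenmoser's salt), C=[N+](C)C.[I-]
Why: The lactone enolate (C-15 is the only α-position) undergoes a Mannich reaction with the iminium salt, and quaternization followed by Hofmann-type elimination installs the exocyclic methylene.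

Step 20
Reactants: 28 bis-silyl ether of the target
Product: 29 CNP0250657.1, (1S,3R,4S,6R,7Z,11R,12R)-3,4-epoxy-6,11-dihydroxycembra-7,15(17)-dien-16,12-olide
Conditions: HF·pyridine, pyridine, THF, 0 °C to rt
Reagents that add atoms: none
Why: Pyridine-buffered fluoride desilylation frees both hydroxyls under conditions that should spare the epoxide and the α-methylene lactone.

**Compound list**

1 | nerol, (2Z)-3,7-dimethylocta-2,6-dien-1-ol | CC(C)=CCC/C(C)=C\CO | starting material
2 | (2R,3S)-2,3-epoxynerol | OC[C@H]1O[C@@]1(C)CCC=C(C)C | intermediate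
3 | tert-butyl{[(2R,3S)-3-methyl-3-(4-methylpent-3-en-1-yl)oxiran-2-yl]methoxy}diphenylsilane | CC(C)(C)[Si](c1ccccc1)(c1ccccc1)OC[C@H]1O[C@@]1(C)CCC=C(C)C | intermediate
4 | (2E)-5-[(2S,3R)-3-{[tert-butyl(diphenyl)silyl]oxymethyl}-2-methyloxiran-2-yl]pent-2-enal | CC(C)(C)[Si](c1ccccc1)(c1ccccc1)OC[C@H]1O[C@@]1(C)CC/C=C/C=O | intermediate
5 | di-tert-butyl malonate | CC(C)(C)OC(=O)CC(=O)OC(C)(C)C | starting material
6 | di-tert-butyl 2-[(3S)-1-[(2S,3R)-3-{[tert-butyl(diphenyl)silyl]oxymethyl}-2-methyloxiran-2-yl]-5-oxopentan-3-yl]propanedioate | O=CC[C@H](CC[C@]1(C)O[C@@H]1CO[Si](c1ccccc1)(c1ccccc1)C(C)(C)C)C(C(=O)OC(C)(C)C)C(=O)OC(C)(C)C | intermediate (not isolated)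
7 | (4S,7R)-7-[(1R)-2-{[tert-butyl(diphenyl)silyl]oxy}-1-hydroxyethyl]-7-methyl-2-oxo-4-(2-oxoethyl)oxepane-3-carboxylic acid, both C-3 epimers | O=CC[C@H]1C(C(=O)O)C(=O)O[C@](C)(CC1)[C@H](O)CO[Si](c1ccccc1)(c1ccccc1)C(C)(C)C | intermediate (not isolated)
8 | 2-[(4S,7R)-7-[(1R)-2-{[tert-butyl(diphenyl)silyl]oxy}-1-hydroxyethyl]-7-methyl-2-oxooxepan-4-yl]acetaldehyde | O=CC[C@H]1CC(=O)O[C@](C)(CC1)[C@H](O)CO[Si](c1ccccc1)(c1ccccc1)C(C)(C)C | intermediate
9 | 2-[(4S,7R)-7-[(1R)-1-{[tert-butyl(dimethyl)silyl]oxy}-2-{[tert-butyl(diphenyl)silyl]oxy}ethyl]-7-methyl-2-oxooxepan-4-yl]acetaldehyde | O=CC[C@H]1CC(=O)O[C@](C)(CC1)[C@H](O[Si](C)(C)C(C)(C)C)CO[Si](c1ccccc1)(c1ccccc1)C(C)(C)C | intermediate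
10 | (4S,7R)-7-[(1R)-1-{[tert-butyl(dimethyl)silyl]oxy}-2-{[tert-butyl(diphenyl)silyl]oxy}ethyl]-4-[(2Z)-3-iodobut-2-en-1-yl]-7-methyloxepan-2-one | C/C(I)=C/C[C@H]1CC(=O)O[C@](C)(CC1)[C@H](O[Si](C)(C)C(C)(C)C)CO[Si](c1ccccc1)(c1ccccc1)C(C)(C)C | intermediate
11 | (4S,7R)-7-[(1R)-1-{[tert-butyl(dimethyl)silyl]oxy}-2-hydroxyethyl]-4-[(2Z)-3-iodobut-2-en-1-yl]-7-methyloxepan-2-one | C/C(I)=C/C[C@H]1CC(=O)O[C@](C)(CC1)[C@H](O[Si](C)(C)C(C)(C)C)CO | intermediate
12 | (2S)-2-{[tert-butyl(dimethyl)silyl]oxy}-2-[(2R,5S)-5-[(2Z)-3-iodobut-2-en-1-yl]-2-methyl-7-oxooxepan-2-yl]acetaldehyde | C/C(I)=C/C[C@H]1CC(=O)O[C@](C)(CC1)[C@H](O[Si](C)(C)C(C)(C)C)C=O | intermediate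
13 | (4S,7R)-7-[(1R)-1-{[tert-butyl(dimethyl)silyl]oxy}prop-2-en-1-yl]-4-[(2Z)-3-iodobut-2-en-1-yl]-7-methyloxepan-2-one | C/C(I)=C/C[C@H]1CC(=O)O[C@](C)(CC1)[C@H](O[Si](C)(C)C(C)(C)C)C=C | intermediate
14 | (4S,7R)-7-[(1R)-1-{[tert-butyl(dimethyl)silyl]oxy}prop-2-en-1-yl]-4-[(2Z)-4-hydroxy-3-methylbut-2-en-1-yl]-7-methyloxepan-2-one | OC/C(C)=C\C[C@H]1CC(=O)O[C@](C)(CC1)[C@H](O[Si](C)(C)C(C)(C)C)C=C | intermediate
15 | (2Z)-4-[(4S,7R)-7-[(1R)-1-{[tert-butyl(dimethyl)silyl]oxy}prop-2-en-1-yl]-7-methyl-2-oxooxepan-4-yl]-2-methylbut-2-en-1-yl methyl carbonate | COC(=O)OC/C(C)=C\C[C@H]1CC(=O)O[C@](C)(CC1)[C@H](O[Si](C)(C)C(C)(C)C)C=C | intermediate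
16 | (4S,7R)-7-[(1R)-1-{[tert-butyl(dimethyl)silyl]oxy}prop-2-en-1-yl]-7-methyl-4-[(2R)-3-methyl-2-(4,4,5,5-tetramethyl-1,3,2-dioxaborolan-2-yl)but-3-en-1-yl]oxepan-2-one | C=C(C)[C@H](B1OC(C)(C)C(C)(C)O1)C[C@H]1CC(=O)O[C@](C)(CC1)[C@H](O[Si](C)(C)C(C)(C)C)C=C | intermediate
17 | but-2-yn-1-ol | CC#CCO | starting material
18 | sodium cyclic alkenylalanate from trans-hydroalumination of 17 | CC1=CCO[Al-]1(OCCOC)OCCOC.[Na+] | intermediate (not isolated)
19 | (2Z)-3-iodobut-2-en-1-ol | C/C(I)=C/CO | intermediate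
20 | (2Z)-3-iodobut-2-enal | C/C(I)=C/C=O | intermediate
21 | (4S,7R)-7-[(1R)-1-{[tert-butyl(dimethyl)silyl]oxy}prop-2-en-1-yl]-4-[(2Z,5R,6Z)-5-hydroxy-7-iodo-3-methylocta-2,6-dien-1-yl]-7-methyloxepan-2-one | C/C(I)=C/[C@H](O)C/C(C)=C\C[C@H]1CC(=O)O[C@](C)(CC1)[C@H](O[Si](C)(C)C(C)(C)C)C=C | intermediate
22 | (4S,7R)-7-[(1R)-1-{[tert-butyl(dimethyl)silyl]oxy}prop-2-en-1-yl]-4-{[(2R,3S)-3-[(2R,3Z)-2-hydroxy-4-iodopent-3-en-1-yl]-3-methyloxiran-2-yl]methyl}-7-methyloxepan-2-one | C/C(I)=C/[C@H](O)C[C@]1(C)O[C@@H]1C[C@H]2CC(=O)O[C@](C)(CC2)[C@H](O[Si](C)(C)C(C)(C)C)C=C | intermediate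
23 | C-6 tert-butyldimethylsilyl ether of 22 | C/C(I)=C/[C@H](O[Si](C)(C)C(C)(C)C)C[C@]1(C)O[C@@H]1C[C@H]2CC(=O)O[C@](C)(CC2)[C@H](O[Si](C)(C)C(C)(C)C)C=C | intermediate
24 | B-alkyl-9-borabicyclo[3.3.1]nonane from hydroboration of the vinyl group of 23 (boron on C-9) | C/C(I)=C/[C@H](O[Si](C)(C)C(C)(C)C)C[C@]1(C)O[C@@H]1C[C@H]2CC(=O)O[C@](C)(CC2)[C@H](O[Si](C)(C)C(C)(C)C)CCB1C2CCCC1CCC2 | intermediate (not isolated)
25 | (1S,3R,4S,6R,7Z,11R,12R)-6,11-bis{[tert-butyl(dimethyl)silyl]oxy}-3,4-epoxy-17-norcembr-7-en-16,12-olide | O=C1O[C@]2(C)CC[C@H](C1)C[C@H]1O[C@@]1(C)C[C@@H](O[Si](C)(C)C(C)(C)C)/C=C(/C)CC[C@H]2O[Si](C)(C)C(C)(C)C | intermediate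
26 | 15-(dimethylaminomethyl) derivative of 25, both C-15 epimers | CN(C)CC1C(=O)O[C@]2(C)CC[C@H]1C[C@H]1O[C@@]1(C)C[C@@H](O[Si](C)(C)C(C)(C)C)/C=C(/C)CC[C@H]2O[Si](C)(C)C(C)(C)C | intermediate (not isolated)
27 | 15-(trimethylammoniomethyl) iodide of 25, both C-15 epimers | C[N+](C)(C)CC1C(=O)O[C@]2(C)CC[C@H]1C[C@H]1O[C@@]1(C)C[C@@H](O[Si](C)(C)C(C)(C)C)/C=C(/C)CC[C@H]2O[Si](C)(C)C(C)(C)C.[I-] | intermediate (not isolated)
28 | (1S,3R,4S,6R,7Z,11R,12R)-6,11-bis{[tert-butyl(dimethyl)silyl]oxy}-3,4-epoxycembra-7,15(17)-dien-16,12-olide | C=C1C(=O)O[C@]2(C)CC[C@H]1C[C@H]1O[C@@]1(C)C[C@@H](O[Si](C)(C)C(C)(C)C)/C=C(/C)CC[C@H]2O[Si](C)(C)C(C)(C)C | intermediate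
29 | CNP0250657.1, (1S,3R,4S,6R,7Z,11R,12R)-3,4-epoxy-6,11-dihydroxycembra-7,15(17)-dien-16,12-olide | C=C1C(=O)O[C@]2(C)CC[C@H]1C[C@H]1O[C@@]1(C)C[C@@H](O)/C=C(/C)CC[C@H]2O | target

**Step count and risks**

Total step count: 20. Longest linear sequence: 18 steps (steps 1 to 12 and 15 to 20).

Steps most likely to fail:

Step 4. In the acid stage the protonated trisubstituted epoxide may rearrange by hydride shift or be captured by trifluoroacetate faster than the ester oxygen closes the seven-membered ring, and the hindered malonate may add slowly in the Michael stage. The fallback sets out from 4 and separates the events under milder conditions. The same aminocatalyst adds diallyl malonate to give the diallyl malonate adduct F1. Pd(PPh3)4 with formic acid and triethylamine then removes both allyl groups, and gentle warming decarboxylates the diacid to the epoxy acid F2. A catalytic amount of camphorsulfonic acid in CH2Cl2 should then close the free epoxy acid to the hydroxy lactone, which comes back to the route at 8.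

Step 12. Catalyst control over the boron-bearing carbon may be poor (mismatch with the resident stereocentres or a competing unselective pathway), which would erode the configuration passed on to C-6. The fallback sets out from 15 and sets C-6 by reagent-controlled carbonyl reduction instead of chirality transfer. Borylation with CuCl and an achiral bisphosphine gives the boronate as a C-3 epimer mixture F3. Allylboration of 20 still gives the Z C-3=C-4 alkene but a mixture at C-6, the dienol F4. Dess–Martin oxidation gives the enone F5, and Corey–Bakshi–Shibata reduction with the (S)-methyl oxazaborolidine and catecholborane should give the 6R carbinol, coming back to the route at 21.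

Step 18. Intermolecular coupling to oligomers, protodeboronation or β-hydride elimination may outrun ring closure, and the aqueous base may open the lactone. The fallback sets out from 23 and closes the same bond through an organozinc under base-free conditions. Hydroboration as before followed by NaBO3 oxidation gives the primary alcohol F6, and I2, PPh3 and imidazole convert it into the primary iodide F7. Zinc insertion into the alkyl iodide and an intramolecular Negishi coupling with Pd(PPh3)4 at high dilution should then give the macrocycle, coming back to the route at 25.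

Further compounds
F1 | step 4 | diallyl 2-[(3S)-1-[(2S,3R)-3-{[tert-butyl(diphenyl)silyl]oxymethyl}-2-methyloxiran-2-yl]-5-oxopentan-3-yl]propanedioate | O=CC[C@H](CC[C@]1(C)O[C@@H]1CO[Si](c1ccccc1)(c1ccccc1)C(C)(C)C)C(C(=O)OCC=C)C(=O)OCC=C
F2 | step 4 | (3S)-5-[(2S,3R)-3-{[tert-butyl(diphenyl)silyl]oxymethyl}-2-methyloxiran-2-yl]-3-(2-oxoethyl)pentanoic acid | O=CC[C@H](CC[C@]1(C)O[C@@H]1CO[Si](c1ccccc1)(c1ccccc1)C(C)(C)C)CC(=O)O
F3 | step 12 | allylboronate 16 as a mixture of epimers at the boron-bearing carbon | C=C(C)C(B1OC(C)(C)C(C)(C)O1)C[C@H]1CC(=O)O[C@](C)(CC1)[C@H](O[Si](C)(C)C(C)(C)C)C=C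
F4 | step 12 | dienol 21 as a mixture of epimers at C-6 | C/C(I)=C/C(O)C/C(C)=C\C[C@H]1CC(=O)O[C@](C)(CC1)[C@H](O[Si](C)(C)C(C)(C)C)C=C
F5 | step 12 | (4S,7R)-7-[(1R)-1-{[tert-butyl(dimethyl)silyl]oxy}prop-2-en-1-yl]-4-[(2Z,6Z)-7-iodo-3-methyl-5-oxoocta-2,6-dien-1-yl]-7-methyloxepan-2-one | C/C(I)=C/C(=O)C/C(C)=C\C[C@H]1CC(=O)O[C@](C)(CC1)[C@H](O[Si](C)(C)C(C)(C)C)C=C
F6 | step 18 | primary alcohol from hydroboration and oxidation of 23 (hydroxyl on C-9) | C/C(I)=C/[C@H](O[Si](C)(C)C(C)(C)C)C[C@]1(C)O[C@@H]1C[C@H]2CC(=O)O[C@](C)(CC2)[C@H](O[Si](C)(C)C(C)(C)C)CCO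
F7 | step 18 | primary iodide from F6 (iodine on C-9) | C/C(I)=C/[C@H](O[Si](C)(C)C(C)(C)C)C[C@]1(C)O[C@@H]1C[C@H]2CC(=O)O[C@](C)(CC2)[C@H](O[Si](C)(C)C(C)(C)C)CCI
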